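The data are simulated for an exercise.

Early in both runs E fell and D rose, and I wanted to know where each E went once it had left.

all flasks: E 0.20 mM

| flask | X | J | Z | remark | time |
|---|---|---|---|---|---|
| Wednesday's | 0.60 mM | 1 µM | 2 µM | the very flask that is asked about, followed so far |  |
| Saturday's | 0.60 mM | 1 µM | 4 µM | run made earlier |  |
| flask | 0.600 mM | 1.0 µM | 2.0 µM |  | 10 min |

Wednesday's run (percent of the E charged)

| time / min | D / % | E / % |
|---|---|---|
| 1.33 | 30.8 | 17.7 |
| 3.00 | 37.1 | 2.0 |
| 4.00 | 37.9 | 2.1 |
| 6.00 | 38.3 | 0.5 |
| 8.00 | 37.7 | 0.3 |
| 10.0 | 38.5 | 0 |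

Saturday's run (percent of the E charged)

| time / s | D / % | E / % |
|---|---|---|
| 10.0 | 6.6 | 80.6 |
| 12.0 | 9.6 | 77.6 |
| 25.0 | 19.9 | 58.5 |
| 40.0 | 30.4 | 42.2 |
| 50.0 | 34.8 | 33.9 |
| 60.0 | 38.0 | 26.7 |
| 80.0 | 44.6 | 17.6 |

(standard deviation of a reading: 0.5 percentage points)

- D, in percent of the E first charged, at 10 min
- the option that brings most further D ("none" if no option brings more than 2 percentage points) (grey / blue / amber / green / none)
- D present, with what was taken out counted in, in percent of the E first charged, after grey
- D present, with what was taken out counted in, in percent of the E first charged, after blue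

- grey: at 10 min add J, 100% of the amount charged, then wait 5.0 min
- blue: at 10 min take out 90% of the D then present, then wait 5.0 min
- amber: change nothing and wait 5.0 min more
- green: at 10 min add X, 50.0% of the amount charged, then wait 5.0 min

- what is taken out of D is counted as made
- "the catalyst" is J with its forms; Z is a second catalyst
- additions bring no volume worth counting

I wrote the balance of E, the limiting reagent, charged at 0.20 mM against 0.600 mM of X: what was charged stands as E, as D, or as an unread rest. Then I took the numbers in turn. The time weighed little, since Wednesday's flask read 38.3% of D at 6.00 min and 38.5% at 10.0 min, with a scatter of 0.5 percentage points. J and X stood at one charge in both runs, so the readings could not weigh them, and that gap stayed open. Z did not show in the fall of E, which read 17.7% on Wednesday at 80 s and 17.6% on Saturday at 80.0 s, but Z did show in what E became.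

Wednesday's last three readings averaged 38.2% of D, so the rest was 61.8% and D per part of the rest was 0.618. On Saturday, D was 54.1% of the E consumed, which gives 1.18, about twice Wednesday's figure on twice the Z. Wednesday's flask gave 0.309 µM⁻¹, and this number, D per part of the rest for each µM of Z, I called the fork ratio, a selectivity factor per unit of Z; Saturday's reading gave 0.295 µM⁻¹.

So I committed to 38.2% at the asked time. E read 0% by then, and D had stayed flat beside the rest, so I expected no option to clear 2 points.

The forecast gave 38.1%, best none, 38.1% after grey and 38.1% after blue: “E is gone by 10 min, so J, X, waiting or removing D should add nothing.” Mine and its figure rest on the same plateau, so their nearness is no check.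

The flask gave 38.0%, with 38.0% after grey, 38.0% after blue and none as the best option.

    E + J → J + L (k = 21500 M⁻¹ s⁻¹)
    X + Z + L → Z + D (k = 5.37 × 10⁷ M⁻² s⁻¹)
    L → Q (k = 0.0985 s⁻¹)

The forecast stood, and a different charge of X or of Z would turn it wrong: the answer had moved by 5 points at 0.485 mM or 0.735 mM of X, and at 1.59 µM or 2.48 µM of Z. The fork ratio 0.309 µM⁻¹, read at 0.60 mM of X and put on the neighbour flask with the same X and 0.800 µM of Z, gives D a share of 19.8%, and that neighbour stood at 20.2%.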